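**Retrosynthetic overview**
1. Target 19 is an apigenin unit bonded through its C3 to C8 of a (2S)-5,7,4'-trihydroxyflavan. The last step is sixfold O-debenzylation of hexabenzyl ether 18.
2. Key disconnection: ring C of the flavan is cut at C4–C4a and O1–C8a together. This gives aryl iodide 12 (iodine on the future C8a, C–H on the future C4a) and (S)-2-aryloxetane 17. In the forward direction a palladium/norbornene annulation inserts the A-ring edge C4a–C8a into the strained O–CH2 bond, expanding the four-membered ring to a six-membered one.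
3. Enabling feature: the chain O1–C2–C3–C4 of ring C sits on two adjacent A-ring carbons. Its two ends can be tied to each other as an oxetane (an O1–C4 bond absent from the target, about 25 kcal/mol of strain) without touching C2. C8a lies between a free C–H (C4a) and C8, whose flavon-3-yl group is the ortho blocking group this catalysis needs.
4. Iodide 12 comes from tri-O-benzylapigenin 6 by C3 zincation, Negishi coupling at the C–I bond of 9, and Br-to-I exchange. Oxetane 17 comes from a CBS reduction that sets C2, followed by Williamson closure.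
5. Ring order: flavone ring C (step 3), oxetane (step 10), flavan ring C (step 11).

Key step: step 11

Assumption: the structure fixes only C2 of the flavan as (S). The hindered C3–C8 axis carries no descriptor, so rotamers or atropisomers about it (in 11, 12, 18 and 19) are treated as one compound.

Step 1
Reactants: 1 2',4',6'-trihydroxyacetophenone
Product: 2 1-[2,4-bis(benzyloxy)-6-hydroxyphenyl]ethan-1-one
Conditions: BnBr (2.1 equiv), K2CO3 (2.2 equiv), acetone, reflux
Reagents that add atoms: benzyl bromide BrCc1ccccc1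
Why: Williamson etherification, in which the two free phenols react while the OH that is hydrogen-bonded to the acetyl carbonyl stays untouched at two equivalents of benzyl bromide.

Step 2
Reactants: 2 1-[2,4-bis(benzyloxy)-6-hydroxyphenyl]ethan-1-one; 3 4-(benzyloxy)benzaldehyde
Product: 4 (E)-1-[2,4-bis(benzyloxy)-6-hydroxyphenyl]-3-[4-(benzyloxy)phenyl]prop-2-en-1-one
Conditions: KOH (aq. 50 %), EtOH, rt
Reagents that add atoms: none
Why: Claisen–Schmidt condensation of the methyl ketone enolate with a non-enolisable aldehyde, the E1cB loss of water giving the conjugated (E)-enone.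

Step 3
Reactants: 4 (E)-chalcone
Product: 6 5,7-bis(benzyloxy)-2-[4-(benzyloxy)phenyl]-4H-chromen-4-one (tri-O-benzylapigenin), via flavanone 5 (not isolated)
Conditions: I2 (10 mol %), DMSO, 120 °C
Reagents that add atoms: none
Why: Iodine-catalysed oxidative cyclisation of a 2'-hydroxychalcone, in which 6-endo oxa-Michael closure gives flavanone 5 and iodine dehydrogenates it at C2–C3 while DMSO reoxidises the iodide, conditions that aryl benzyl ethers tolerate.

Step 4
Reactants: 7 5-bromoresorcinol
Product: 8 1,3-bis(benzyloxy)-5-bromobenzene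
Conditions: BnBr (2.2 equiv), K2CO3 (2.5 equiv), DMF, rt
Reagents that add atoms: benzyl bromide BrCc1ccccc1
Why: Williamson etherification of both phenols.

Step 5
Reactants: 8 1,3-bis(benzyloxy)-5-bromobenzene
Product: 9 1,5-bis(benzyloxy)-3-bromo-2-iodobenzene
Conditions: NIS (1.05 equiv), TFA (cat.), MeCN, 0 °C to rt
Reagents that add atoms: N-iodosuccinimide O=C1CCC(=O)N1I
Why: Electrophilic aromatic iodination, which should go para to one benzyloxy group and ortho to the other (next to bromine) and not into the more crowded position between the two ethers, as is usual for 5-haloresorcinol diethers.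

Step 6
Reactants: 6 tri-O-benzylapigenin; 9 1,5-bis(benzyloxy)-3-bromo-2-iodobenzene
Product: 11 3-[2,4-bis(benzyloxy)-6-bromophenyl]-5,7-bis(benzyloxy)-2-[4-(benzyloxy)phenyl]-4H-chromen-4-one, via flavon-3-ylzinc chloride 10 (not isolated)
Conditions: TMPZnCl·LiCl (1.3 equiv), MgCl2 (1.3 equiv), THF, −20 °C to rt; then 9, Pd(OAc)2 (4 mol %), SPhos (8 mol %), 50 °C
Reagents that add atoms: none
Why: Directed zincation of the chromone C3–H (MgCl2 on the C4 carbonyl steers the amide base, C2 being blocked) followed by Negishi coupling, in which zerovalent palladium inserts into the C–I bond of 9 much faster than into its C–Br bond and SPhos copes with the doubly flanked partners.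

Step 7
Reactants: 11 bromoaryl flavone
Product: 12 3-[2,4-bis(benzyloxy)-6-iodophenyl]-5,7-bis(benzyloxy)-2-[4-(benzyloxy)phenyl]-4H-chromen-4-one
Conditions: NaI (2 equiv), CuI (10 mol %), trans-N,N'-dimethylcyclohexane-1,2-diamine (20 mol %), 1,4-dioxane, 110 °C
Reagents that add atoms: sodium iodide [Na+].[I-]
Why: Copper-catalysed aromatic Finkelstein reaction, driven by precipitation of NaBr from dioxane, which supplies the more reactive halide for the key step and touches neither the benzyl ethers nor the chromone.

Step 8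
Reactants: 13 4-(benzyloxy)phenylmagnesium bromide (commercial THF solution); 14 3-chloropropanoyl chloride
Product: 15 1-[4-(benzyloxy)phenyl]-3-chloropropan-1-one
Conditions: 14 (1.1 equiv), CuI (5 mol %), THF, −40 °C, slow addition of 13; cold aq. NH4Cl
Reagents that add atoms: none
Why: Copper-catalysed acylation of a Grignard reagent with an acid chloride, where slow addition at low temperature keeps the basic reagent scarce so that neither a second addition nor loss of HCl from the β-chloro ketone should compete.

Step 9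
Reactants: 15 1-[4-(benzyloxy)phenyl]-3-chloropropan-1-one
Product: 16 (S)-1-[4-(benzyloxy)phenyl]-3-chloropropan-1-ol
Conditions: (R)-Me-CBS oxazaborolidine (10 mol %), BH3·SMe2 (0.7 equiv), THF, −20 °C; aq. NH4Cl work-up
Reagents that add atoms: none
Why: Corey–Bakshi–Shibata reduction, in which the (R)-oxazaborolidine binds borane and the ketone with the aryl group as the large substituent and delivers hydride to the face that gives the (S)-carbinol, the future C2 of the flavan.

Step 10
Reactants: 16 (S)-chloro alcohol
Product: 17 (S)-2-[4-(benzyloxy)phenyl]oxetane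
Conditions: KOtBu (1.2 equiv), THF, 0 °C to rt; chromatography on base-washed silica
Reagents that add atoms: none
Why: Intramolecular Williamson etherification (4-exo-tet) at the primary chloride, which leaves the bonds of the stereocentre untouched so that the (S) configuration is retained.

Step 11
Reactants: 12 iodoaryl flavone; 17 (S)-2-[4-(benzyloxy)phenyl]oxetane
Product: 18 5,7-bis(benzyloxy)-3-{(2S)-5,7-bis(benzyloxy)-2-[4-(benzyloxy)phenyl]chroman-8-yl}-2-[4-(benzyloxy)phenyl]-4H-chromen-4-one (hexa-O-benzyl daphnodorin D2)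
Conditions: Pd(OAc)2 (10 mol %), RuPhos (20 mol %), isopropyl bicyclo[2.2.1]hept-2-ene-2-carboxylate (50 mol %), Cs2CO3 (2.5 equiv), 17 (2 equiv), 1,4-dioxane, 100 °C, Ar
Reagents that add atoms: none
Why: Proposed new method: zerovalent palladium inserts into the C–I bond of 12, the norbornene ester carbopalladates, and carbonate-assisted metalation of the only free ortho C–H (the future C4a) gives the aryl–norbornyl palladacycle, whose electron-rich divalent palladium opens the oxetane by SN2-type oxidative addition at the unhindered O–CH2 carbon with release of ring strain; aryl–alkyl reductive elimination from tetravalent palladium then makes C4–C4a, the now doubly ortho-flanked aryl group expels the norbornene by β-carbon elimination, and the tethered alkoxide forms O1–C8a by C–O reductive elimination. The closest known reaction type is the palladium/norbornene (Catellani-type) annulation of aryl iodides with epoxides to 2,3-dihydrobenzofurans and with aziridines to indolines, joined to the Buchwald–Hartwig intramolecular etherification of secondary alcohols to 2-substituted chromans, and what is new is the four-membered ether as alkylating partner. Ring C of the flavan is closed by reductive elimination from a seven-membered aryl palladium alkoxide chelate, so that overall the A-ring edge C4a–C8a is inserted into the O–CH2 bond of the oxetane. No stereocentre is created: C2 is carried over from 17 with retention because none of its bonds is touched, and bulky, electron-rich RuPhos is chosen so that C–O reductive elimination outruns β-hydride elimination of the benzylic alkoxide. Site selectivity on the arene is secured by the flavon-3-yl group at C8, which blocks the second ortho position and supplies the bulk that drives norbornene extrusion, while the C5 benzyloxy group acidifies C4a–H, and opening of the oxetane at CH2 instead of benzylic C2 follows from the steric demand of the palladacycle and the absence of any Lewis or Brønsted acid. Direct arylation of ring B of the flavone should stay behind, because its planar product would press the C7 benzyloxy group against the C4 carbonyl, and the ester on the norbornene double bond retards collapse of the palladacycle and a second insertion.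

Step 12
Reactants: 18 hexa-O-benzyl daphnodorin D2
Product: 19 daphnodorin D2, 5,7-dihydroxy-3-[(2S)-5,7-dihydroxy-2-(4-hydroxyphenyl)chroman-8-yl]-2-(4-hydroxyphenyl)-4H-chromen-4-one
Conditions: H2 (1 atm), Pd(OH)2/C, THF–MeOH, rt
Reagents that add atoms: none
Why: Hydrogenolysis of the six aryl benzyl ethers under neutral conditions, which should be much faster than cleavage of the cyclic benzylic O1–C2 bond and leaves the tetrasubstituted C2=C3 bond of the flavone and the stereocentre intact.

**Compound list**
1 | 2',4',6'-trihydroxyacetophenone | CC(=O)c1c(O)cc(O)cc1O | starting material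
2 | 1-[2,4-bis(benzyloxy)-6-hydroxyphenyl]ethan-1-one | CC(=O)c1c(O)cc(OCc2ccccc2)cc1OCc1ccccc1 | intermediate
3 | 4-(benzyloxy)benzaldehyde | O=Cc1ccc(OCc2ccccc2)cc1 | starting material
4 | (E)-1-[2,4-bis(benzyloxy)-6-hydroxyphenyl]-3-[4-(benzyloxy)phenyl]prop-2-en-1-one | O=C(/C=C/c1ccc(OCc2ccccc2)cc1)c1c(O)cc(OCc2ccccc2)cc1OCc1ccccc1 | intermediate
5 | racemic 5,7-bis(benzyloxy)-2-[4-(benzyloxy)phenyl]chroman-4-one (flavanone, not isolated) | O=C1CC(c2ccc(OCc3ccccc3)cc2)Oc2cc(OCc3ccccc3)cc(OCc3ccccc3)c12 | intermediate
6 | 5,7-bis(benzyloxy)-2-[4-(benzyloxy)phenyl]-4H-chromen-4-one | O=c1cc(-c2ccc(OCc3ccccc3)cc2)oc2cc(OCc3ccccc3)cc(OCc3ccccc3)c12 | intermediate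
7 | 5-bromoresorcinol | Oc1cc(O)cc(Br)c1 | starting material
8 | 1,3-bis(benzyloxy)-5-bromobenzene | Brc1cc(OCc2ccccc2)cc(OCc2ccccc2)c1 | intermediate
9 | 1,5-bis(benzyloxy)-3-bromo-2-iodobenzene | Ic1c(Br)cc(OCc2ccccc2)cc1OCc1ccccc1 | intermediate
10 | {5,7-bis(benzyloxy)-2-[4-(benzyloxy)phenyl]-4-oxo-4H-chromen-3-yl}zinc chloride (not isolated) | O=c1c([Zn]Cl)c(-c2ccc(OCc3ccccc3)cc2)oc2cc(OCc3ccccc3)cc(OCc3ccccc3)c12 | intermediate
11 | 3-[2,4-bis(benzyloxy)-6-bromophenyl]-5,7-bis(benzyloxy)-2-[4-(benzyloxy)phenyl]-4H-chromen-4-one | O=c1c(-c2c(Br)cc(OCc3ccccc3)cc2OCc2ccccc2)c(-c2ccc(OCc3ccccc3)cc2)oc2cc(OCc3ccccc3)cc(OCc3ccccc3)c12 | intermediate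
12 | 3-[2,4-bis(benzyloxy)-6-iodophenyl]-5,7-bis(benzyloxy)-2-[4-(benzyloxy)phenyl]-4H-chromen-4-one | O=c1c(-c2c(I)cc(OCc3ccccc3)cc2OCc2ccccc2)c(-c2ccc(OCc3ccccc3)cc2)oc2cc(OCc3ccccc3)cc(OCc3ccccc3)c12 | intermediate
13 | 4-(benzyloxy)phenylmagnesium bromide | Br[Mg]c1ccc(OCc2ccccc2)cc1 | starting material
14 | 3-chloropropanoyl chloride | O=C(Cl)CCCl | starting material
15 | 1-[4-(benzyloxy)phenyl]-3-chloropropan-1-one | O=C(CCCl)c1ccc(OCc2ccccc2)cc1 | intermediate
16 | (S)-1-[4-(benzyloxy)phenyl]-3-chloropropan-1-ol | O[C@H](c1ccc(OCc2ccccc2)cc1)CCCl | intermediate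
17 | (S)-2-[4-(benzyloxy)phenyl]oxetane | O1[C@H](c2ccc(OCc3ccccc3)cc2)CC1 | intermediate
18 | hexa-O-benzyl daphnodorin D2 | O=c1c(-c2c(OCc3ccccc3)cc(OCc3ccccc3)c3c2O[C@H](c2ccc(OCc4ccccc4)cc2)CC3)c(-c2ccc(OCc3ccccc3)cc2)oc2cc(OCc3ccccc3)cc(OCc3ccccc3)c12 | intermediate
19 | daphnodorin D2 | O=c1c(-c2c(O)cc(O)c3c2O[C@H](c2ccc(O)cc2)CC3)c(-c2ccc(O)cc2)oc2cc(O)cc(O)c12 | target

**Step count**
Total step count: 12. Longest linear sequence: 7 steps (steps 1, 2, 3, 6, 7, 11, 12).

**Steps most likely to fail**

Step 11 (key step).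
- Oxidative addition of the four-membered ether to the palladacycle may be too slow.
- The palladacycle may then collapse with retention of the norbornene, or couple with a second molecule of 12.
- β-Hydride elimination may intervene at the alkoxide stage.
- The oxetane may open at the benzylic carbon, with erosion of configuration.

The fallback uses known chemistry only and makes the flavan first and the flavone–flavan bond last. It sets out from 9 and 17 and returns to the route at 18. Iodine–lithium exchange on 9 (n-BuLi, THF, −78 °C) gives (2,4-bis(benzyloxy)-6-bromophenyl)lithium F1. F1 opens 17 at the O–CH2 carbon in the presence of BF3·OEt2 at −78 °C to give (S)-3-[2,4-bis(benzyloxy)-6-bromophenyl]-1-[4-(benzyloxy)phenyl]propan-1-ol F2. Buchwald–Hartwig intramolecular etherification (Pd(OAc)2, 2-(di-tert-butylphosphino)-1,1'-binaphthyl, Cs2CO3, toluene, 80 °C) closes, with retention, (S)-5,7-bis(benzyloxy)-2-[4-(benzyloxy)phenyl]chromane F3. NIS (CH2Cl2, 0 °C) iodinates the more nucleophilic C8 to give (S)-5,7-bis(benzyloxy)-2-[4-(benzyloxy)phenyl]-8-iodochromane F4. Negishi coupling of F4 with zinc reagent 10, made from 6 as in step 6, gives 18.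

Step 6.
- Transmetalation and reductive elimination at a bond flanked on all four sides may be slow, which would allow protodezincation and homocoupling.
- Insertion into the C–Br bond may begin to compete.

The fallback makes the C3–aryl bond by an intramolecular 1,2-aryl shift instead of a cross-coupling. It sets out from 8 and 2 and returns at 11. Vilsmeier–Haack formylation of 8 (POCl3, DMF) gives 2,4-bis(benzyloxy)-6-bromobenzaldehyde F5. Claisen–Schmidt condensation with 2 (KOH, EtOH) gives (E)-3-[2,4-bis(benzyloxy)-6-bromophenyl]-1-[2,4-bis(benzyloxy)-6-hydroxyphenyl]prop-2-en-1-one F6. Oxidative rearrangement (Tl(NO3)3, MeOH/CH(OMe)3, rt) moves the electron-rich bromoaryl group to the carbon next to the carbonyl. This gives racemic 2-[2,4-bis(benzyloxy)-6-bromophenyl]-1-[2,4-bis(benzyloxy)-6-hydroxyphenyl]-3,3-dimethoxypropan-1-one F7. Catalytic HCl in MeOH at reflux closes 3-[2,4-bis(benzyloxy)-6-bromophenyl]-5,7-bis(benzyloxy)-4H-chromen-4-one F8. Zincation of its acidic C2–H (TMPZnCl·LiCl, THF, no Lewis acid) gives the chromon-2-ylzinc chloride F9. Negishi coupling of F9 with commercial 1-(benzyloxy)-4-iodobenzene (Pd(OAc)2, SPhos) gives 11.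

Step 7.
- The equilibrium halogen exchange may stay incomplete at the hindered position next to the flavone, leaving halide mixtures that are hard to separate.

The fallback replaces the exchange by a metalation and ipso-substitution pair. It sets out from 11 and returns at 12. Palladium-catalysed stannylation (Me3SnSnMe3, Pd(PPh3)4, toluene, 110 °C) gives 3-[2,4-bis(benzyloxy)-6-(trimethylstannyl)phenyl]-5,7-bis(benzyloxy)-2-[4-(benzyloxy)phenyl]-4H-chromen-4-one F10. Iododestannylation (I2, CH2Cl2, 0 °C) should be far faster than iodination of the alkoxyarene rings by unactivated iodine and gives 12.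

**Further compounds**
F1 | step 11 | (2,4-bis(benzyloxy)-6-bromophenyl)lithium | [Li]c1c(Br)cc(OCc2ccccc2)cc1OCc1ccccc1
F2 | step 11 | (S)-3-[2,4-bis(benzyloxy)-6-bromophenyl]-1-[4-(benzyloxy)phenyl]propan-1-ol | O[C@H](c1ccc(OCc2ccccc2)cc1)CCc1c(Br)cc(OCc2ccccc2)cc1OCc1ccccc1
F3 | step 11 | (S)-5,7-bis(benzyloxy)-2-[4-(benzyloxy)phenyl]chromane | c1c(OCc2ccccc2)cc(OCc2ccccc2)c2c1O[C@H](c1ccc(OCc3ccccc3)cc1)CC2
F4 | step 11 | (S)-5,7-bis(benzyloxy)-2-[4-(benzyloxy)phenyl]-8-iodochromane | Ic1c(OCc2ccccc2)cc(OCc2ccccc2)c2c1O[C@H](c1ccc(OCc3ccccc3)cc1)CC2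
F5 | step 6 | 2,4-bis(benzyloxy)-6-bromobenzaldehyde | O=Cc1c(Br)cc(OCc2ccccc2)cc1OCc1ccccc1
F6 | step 6 | (E)-3-[2,4-bis(benzyloxy)-6-bromophenyl]-1-[2,4-bis(benzyloxy)-6-hydroxyphenyl]prop-2-en-1-one | O=C(/C=C/c1c(Br)cc(OCc2ccccc2)cc1OCc1ccccc1)c1c(O)cc(OCc2ccccc2)cc1OCc1ccccc1
F7 | step 6 | racemic 2-[2,4-bis(benzyloxy)-6-bromophenyl]-1-[2,4-bis(benzyloxy)-6-hydroxyphenyl]-3,3-dimethoxypropan-1-one | COC(OC)C(c1c(Br)cc(OCc2ccccc2)cc1OCc1ccccc1)C(=O)c1c(O)cc(OCc2ccccc2)cc1OCc1ccccc1
F8 | step 6 | 3-[2,4-bis(benzyloxy)-6-bromophenyl]-5,7-bis(benzyloxy)-4H-chromen-4-one | O=c1c(-c2c(Br)cc(OCc3ccccc3)cc2OCc2ccccc2)coc2cc(OCc3ccccc3)cc(OCc3ccccc3)c12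
F9 | step 6 | {3-[2,4-bis(benzyloxy)-6-bromophenyl]-5,7-bis(benzyloxy)-4-oxo-4H-chromen-2-yl}zinc chloride | O=c1c(-c2c(Br)cc(OCc3ccccc3)cc2OCc2ccccc2)c([Zn]Cl)oc2cc(OCc3ccccc3)cc(OCc3ccccc3)c12
F10 | step 7 | 3-[2,4-bis(benzyloxy)-6-(trimethylstannyl)phenyl]-5,7-bis(benzyloxy)-2-[4-(benzyloxy)phenyl]-4H-chromen-4-one | O=c1c(-c2c([Sn](C)(C)C)cc(OCc3ccccc3)cc2OCc2ccccc2)c(-c2ccc(OCc3ccccc3)cc2)oc2cc(OCc3ccccc3)cc(OCc3ccccc3)c12
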